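## Structural features

The target 29 is an aryl-substituted 4,9-friedodrimane. It is a trans-decalin (drimane numbering: ring A = C1–C5 and C10, ring B = C5–C10) with an exocyclic methylene on C4, and C9 is linked through the C11 methylene to C1' of a 1',2',3',5'-tetrasubstituted benzene carrying the 2'-O-sulfate, a free 3'-OH and a 5'-CH2OH. Four stereocentres stand in a row around ring B: C5 (quaternary, β-axial CH3), C10 (α-H), C9 (quaternary, β-axial CH3 and α-equatorial CH2Ar) and C8 (β-equatorial CH3). The absolute configuration is 5S,8S,9R,10S, and the methyl groups on C5 and C9 are syn-diaxial. The fragile groups are the C4=CH2 alkene (moves into the ring with acid, is lost on hydrogenation), the aryl sulfate monoester (cleaved by acid, so it comes last) and the electron-rich ring, whose benzylic oxygen para to O-2' ionises easily. The real difficulty is the quaternary C9 wedged between C8 and C10 and 1,3 to the quaternary C5, together with the need to sulfate O-2' and not O-3'. The key step uses two facts: C9 can be carried as a malonate carbon (a radical precursor that stays achiral until its two esters are told apart), and C4=CH2 is the natural end of a 6-exo closure followed by oxidation. The C9–C10 bond (ring B) and the C4–C5 bond (ring A) can therefore be made in one oxidative radical cascade of the acyclic diene 10, with C8 as the only stereocentre set beforehand. Re-derivation from 29 gives 8S and 5E for 10 and 5β-CH3, 8β-CH3, 10α-H for 11; the structures used here are mutually consistent and needed no correction.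

## Logic of the disconnections

29 ⇒ 28 ⇒ 27 ⇒ 25. The two O–Si bonds, the O–S bond of the sulfate and the acetal bond on O-2' are cut first. The sulfate does not survive acid and the two phenolic oxygens must not be confused, so 29 is traced to 28 (silyl groups on O-3' and on the benzylic oxygen), 28 to the single free phenol 27, and 27 to 25, in which O-2' alone carries an acetal. The gain is that the regiochemistry of sulfation is decided by protecting groups placed on the arene before coupling. The forward steps must free O-2' without protic acid, sulfate a phenol with two ortho substituents, and remove silicon under conditions that leave the sulfate alone.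

25 ⇒ 24 ⇒ 22 ⇒ 21. The three C–H bonds of the 9β-methyl group are traced to the C–O bonds of the axial ester of 21. Carrying this carbon as an ester keeps C9 non-enolisable through the coupling and lets both C9 substituents descend from one malonate. The forward demand is a hydride that reaches an ester syn-axial to 5-CH3, and a radical deoxygenation (through 24) of the neopentyl alcohol 22, where substitution is not feasible.

21 ⇒ 20 ⇒ 13 + 17 (through 18 and 19). The C11–C1' bond is cut after C11–H has been changed back to C11–O. Addition of an aryl anion to a neopentyl aldehyde is the dependable way to attach an arene next to a quaternary carbon, and it splits the target into two halves of similar size. In the forward step 18 must attack the aldehyde and not the ester, 19 must be trapped cold before retro-aldol cleavage, and the benzylic C–O bond must leave through a radical, because a cation at C11 would rearrange.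

17 ⇒ 16 ⇒ 15 ⇒ 14. The O–Si bonds, the oxidation level of the benzylic carbon and the acetal bond are removed from the arene. In 14 the formyl group makes the 4-OH (the future O-2') more acidic than the 5-OH, so the two oxygens can be told apart in the first step. The gain is a three-step fragment from a commercial arene. The demand is a mono-protection selective for the more acidic hydroxyl.

13 ⇒ 12 ⇒ 11. No C–C bond is cut here; the C11 oxidation level is traced back to the equatorial ester of 11. A symmetric diester means that C9 poses no stereochemical question in the ring-forming step. The forward reagent must distinguish the equatorial from the axial ester, and that choice creates the C9 stereocentre.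

11 ⇒ 10. The C9–C10 and C4–C5 bonds are cut. Both are ring bonds of a head-to-tail diene cyclisation, so a bicyclic problem becomes an open chain with one stereocentre. The forward cascade must close 6-endo and then 6-exo, must be oxidised only at the final primary radical, and must let C8 control C10 and the trans ring fusion. The diester and the unsubstituted vinyl terminus of 10 are kept. The diester gives a product that cannot be oxidised again, and any auxiliary substituent on the vinyl group would have to be removed later next to the acid-sensitive alkene.

10 ⇒ 9. The C8–CH3 bond is cut as a conjugate addition of a methyl nucleophile. The malonate is both the activating group for this step and the radical precursor for the next. The only stereocentre of 10 then comes from an achiral diene by catalysis, which demands high facial selectivity because every later stereocentre is derived from C8.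

9 ⇒ 7 + 8. The C8=C9 double bond is cut as a condensation of an aldehyde with an active methylene compound. This leads to a commodity diester and a simple dienal. The new double bond must not move out of conjugation.

7 ⇒ 6 ⇒ 3 + 4 (through 5). The C6–C7 bond is cut as a [3,3] rearrangement, which fixes the E geometry of C5=C10 in the same event, so no separate olefination is needed. The demand is a chair transition state with the chain equatorial, and a half-reduction of 6 that stops at the aldehyde.

3 ⇒ 1 + 2. The C5–C10 bond is cut as the addition of an alkenyl organometallic to an aldehyde, giving two commercial compounds. There is no stereochemical demand, since the carbinol centre disappears in the rearrangement.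

## Other disconnections considered

Alternative 1: The cut goes through C7–C8 and C9–C10 of ring B and gives the vinylcyclohexene ketal A1 and tiglic aldehyde A2.
- **Forward key step:** an enantioselective exo Diels–Alder reaction under a cationic chiral oxazaborolidine Lewis acid would give the octalin aldehyde A3.
- **In its favour:** one catalytic step would set C8, C9 and C10. C9 would arrive with its methyl group and the C11 aldehyde already differentiated, so the ester differentiation and the ester-to-methyl sequence of the chosen plan (about five steps) would not be needed. On this point the alternative is the better plan. Absolute control by a catalyst is the equal of the chosen plan's catalytic conjugate addition.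
- **Against it here:** A2 is a sluggish α,β-disubstituted dienophile, and the required regiochemistry joins its quaternary α-carbon to the ring terminus of A1. A3 still lacks the quaternary 5β-CH3, the trans ring fusion and C4=CH2. Reductive methylation of the derived enone at the ring-fusion carbon has no built-in preference for the trans isomer, and olefination of the C4 ketone next to a new quaternary centre is hindered.
- **Comparison:** the mechanism (concerted, catalyst-controlled) is more predictable than a radical cascade. Structurally, the chosen plan solves C5 and C4=CH2 inside its key step and the alternative does not. Step economy is likely to be similar once the C5 problem is counted.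

Alternative 2: The cut goes through C5–C10 and C8–C9 and leads to the tethered enal–dihydrothiepine A4.
- **Forward key step:** an intramolecular endo Diels–Alder reaction (thermal or with a chiral primary amine salt) would close rings A and B and give the sulfide-bridged aldehyde A5.
- **In its favour:** all four stereocentres, including both quaternary carbons, would be set at once. The CH2–S–CH2 bridge guarantees the cis relation of the future 5- and 8-methyl groups, the diene is locked s-cis, and C9 again arrives differentiated. On stereochemical convergence this alternative is better than the chosen plan (four centres against two). A later desulfurisation over nickel would also saturate the C6=C7 bond in the same operation.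
- **Against it here:** A4 is an unusual, multi-step substrate (a 3-substituted 2,7-dihydrothiepine with a ketal tether and a trisubstituted E-enal). The transition state joins a fully substituted diene terminus to an α-branched enal, and amine-salt catalysis of α-branched enals is the less developed case. C4=CH2 can only be installed after the nickel step, which fixes the order of the endgame.
- **Comparison:** the mechanism is cleaner (pericyclic against radical), but the supply of the precursor is much worse than for 10, which takes five steps from commodity chemicals. The overall step count is expected to be longer.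

Alternative 3: No ring is formed. The retrosynthetic cut is at the C9–CH3 and C5–CH3 bonds, which lead back to the aryl drim-8(12)-ene A7, itself available from sclareolide A6.
- **Forward key step:** strong acid (BF3·OEt2 or TfOH, low temperature) would protonate the 8(12)-alkene and drive four suprafacial 1,2-shifts (H9 to C8, CH3 from C10 to C9, H5 to C10, CH3 from C4 to C5), ending in proton loss to the friedodrimane A8.
- **In its favour:** the chirality comes from the pool, the shifts are stereospecific, and A8 has the whole carbon skeleton. On step economy and on the source of absolute configuration this alternative is clearly better than the chosen plan.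
- **Against it here:** all four shifts must run to the end, and the cascade must terminate by proton loss from a methyl group to give the least substituted alkene. The tetrasubstituted 5(10)-alkene and the endocyclic 3-ene are the thermodynamically preferred stopping points, and the same acid can isomerise A8. The electron-rich arene can capture the cations in a Friedel–Crafts cyclisation. The two methyl ethers of A8 would then have to be removed and O-2' distinguished from O-3' without a protecting-group handle.
- **Comparison:** the alkene position rests on a cationic cascade under thermodynamic pull. The chosen plan fixes C4=CH2 kinetically, by β-hydride loss from a primary alkylcopper that has a single β-hydrogen.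

Key step: step 6

Assumptions and conventions:
- The target is taken as the aryl hydrogen sulfate as drawn. Sulfated compounds are written in that neutral form although they would be handled as salts, and the acid form is released at the end by cold H+ ion exchange.
- The sense of induction of the phosphoramidite ligand in step 5 is assumed to be assignable by a test reaction; the enantiomer that delivers (S)-10 is used.
- α/β refer to drimane numbering with 5-CH3 as β. Ar* = 2-(methoxymethoxy)-3-[(triisopropylsilyl)oxy]-5-{[(triisopropylsilyl)oxy]methyl}phenyl.

## Route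

Step 1
Reactants: 1 hex-5-enal; 2 isopropenylmagnesium bromide
Product: 3 (±)-2-methylocta-1,7-dien-3-ol
Conditions: THF, −78 → 0 °C; aq. NH4Cl
Reagents that add atoms: none
Why: Grignard 1,2-addition of the alkenyl nucleophile to the aldehyde; the carbinol centre is left racemic because it becomes sp2 in step 2.

Step 2
Reactants: 3 (±)-2-methylocta-1,7-dien-3-ol; 4 triethyl orthoacetate
Product: 6 ethyl (4E)-4-methyldeca-4,9-dienoate, via mixed ketene acetal 5 (not isolated)
Conditions: 4 (5 equiv), EtCO2H (cat.), 140 °C, EtOH distilled off
Reagents that add atoms: none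
Why: Johnson–Claisen rearrangement: acid-catalysed exchange gives ketene acetal 5, whose chair [3,3] transition state holds the pentenyl chain equatorial and so should give the E trisubstituted C5=C10 alkene; the terminal vinyl group is a spectator.

Step 3
Reactants: 6 ethyl (4E)-4-methyldeca-4,9-dienoate
Product: 7 (4E)-4-methyldeca-4,9-dienal
Conditions: i-Bu2AlH (1.05 equiv), CH2Cl2, −78 °C; aq. potassium sodium tartrate
Reagents that add atoms: none
Why: Partial reduction of an ester by i-Bu2AlH; the aluminium hemiacetal is stable at −78 °C and collapses to the aldehyde only on work-up, and the alkenes are inert.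

Step 4
Reactants: 7 (4E)-4-methyldeca-4,9-dienal; 8 dimethyl malonate
Product: 9 dimethyl 2-[(4E)-4-methyldeca-4,9-dien-1-ylidene]propanedioate
Conditions: piperidine (0.1 equiv), AcOH (0.1 equiv), 4 Å molecular sieves, toluene, 40 °C
Reagents that add atoms: none
Why: Knoevenagel condensation under amine–acid catalysis with removal of water; the buffered conditions should limit migration of the new double bond to the β,γ-position.

Step 5
Reactants: 9 dimethyl 2-[(4E)-4-methyldeca-4,9-dien-1-ylidene]propanedioate
Product: 10 dimethyl 2-[(2S,5E)-5-methylundeca-5,10-dien-2-yl]propanedioate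
Conditions: Me2Zn (2.5 equiv), Cu(OTf)2 (2 mol %), BINOL-derived bis(1-phenylethyl)amine phosphoramidite (4 mol %), toluene, −40 → −20 °C; aq. NH4Cl
Reagents that add atoms: dimethylzinc, C[Zn]C
Why: Copper-catalysed asymmetric conjugate addition of a dialkylzinc to an alkylidene malonate; the chiral copper–phosphoramidite complex selects the enantiotopic face of C8 and sets 8S, and the isolated alkenes do not react.

Step 6
Reactants: 10 dimethyl 2-[(2S,5E)-5-methylundeca-5,10-dien-2-yl]propanedioate
Product: 11 dimethyl (2S,4aS,8aR)-2,4a-dimethyl-5-methylideneoctahydronaphthalene-1,1(2H)-dicarboxylate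
Conditions: Mn(OAc)3·2H2O (2.2 equiv, in portions), Cu(OAc)2·H2O (0.1 equiv), degassed AcOH, 0.01 M, 70 °C
Reagents that add atoms: none
Why: Trivalent manganese forms the manganese enolate of the malonate and oxidises it to the electrophilic C9 malonyl radical. This radical closes ring B 6-endo-trig at C10, the less substituted end of the E alkene, because 5-exo attack at the methyl-bearing C5 would build a quaternary centre. In the chair transition state the C8 methyl sits equatorial (where it also avoids A(1,3)-type strain with the in-plane ester) and the E geometry forces C1 equatorial, so C10 is set with its hydrogen α and C1 cis to the 8-methyl. The tertiary C5 radical then closes ring A 6-exo-trig at C4 of the vinyl group; the axial ester on C9 shields the β lobe of this radical, so the tether bonds to the α lobe, the 5-methyl ends β-axial and the fusion is trans. Divalent copper captures the primary radical and the alkylcopper loses its only β-hydrogen (on C4) to give C4=CH2, while trivalent manganese reoxidises monovalent copper so that copper is needed only in catalytic amount. The closest known reaction type is the Mn(OAc)3/Cu(OAc)2 oxidative free-radical polycyclisation of unsaturated malonates and β-keto esters with alkene termination. The selectivity needed is that the slow 6-exo closure outruns oxidation of the tertiary radical and 1,5-hydrogen transfer from C3; the low steady concentration of both oxidants, the high dilution and the ring-held equatorial tether are meant to secure this. The product has no hydrogen on C9 and cannot be oxidised further.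

Step 7
Reactants: 11 dimethyl (2S,4aS,8aR)-2,4a-dimethyl-5-methylideneoctahydronaphthalene-1,1(2H)-dicarboxylate
Product: 12 methyl (1S,2S,4aS,8aR)-1-(hydroxymethyl)-2,4a-dimethyl-5-methylidenedecahydronaphthalene-1-carboxylate (9α-CH2OH; 9β-CO2Me)
Conditions: i-Bu2AlH (2.3 equiv), CH2Cl2, −78 → −40 °C; aq. potassium sodium tartrate
Reagents that add atoms: none
Why: Group-selective hydride reduction of diastereotopic esters: the equatorial ester is open, whereas the axial ester is shielded by the syn-axial 5-CH3, so only the equatorial ester should be reduced; this choice defines C9.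

Step 8
Reactants: 12 methyl (1S,2S,4aS,8aR)-1-(hydroxymethyl)-2,4a-dimethyl-5-methylidenedecahydronaphthalene-1-carboxylate
Product: 13 methyl (1S,2S,4aS,8aR)-1-formyl-2,4a-dimethyl-5-methylidenedecahydronaphthalene-1-carboxylate
Conditions: Dess–Martin periodinane, NaHCO3, CH2Cl2, 0 °C → rt
Reagents that add atoms: none
Why: Dess–Martin oxidation under buffered conditions; the aldehyde is non-enolisable (quaternary C9) and the exocyclic alkene is untouched.

Step 9
Reactants: 14 3-bromo-4,5-dihydroxybenzaldehyde
Product: 15 3-bromo-5-hydroxy-4-(methoxymethoxy)benzaldehyde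
Conditions: MOMCl (1.05 equiv), i-Pr2NEt (1.1 equiv), THF, −20 → 0 °C
Reagents that add atoms: chloromethyl methyl ether, COCCl
Why: Regioselective O-alkylation of a catechol aldehyde: the 4-OH is para to the formyl group and ortho to bromine and is the more acidic one, so with one equivalent of a weak base only its phenoxide should form and be trapped.

Step 10
Reactants: 15 3-bromo-5-hydroxy-4-(methoxymethoxy)benzaldehyde
Product: 16 3-bromo-5-(hydroxymethyl)-2-(methoxymethoxy)phenol
Conditions: NaBH4, MeOH/THF, 0 °C
Reagents that add atoms: none
Why: Borohydride reduction of the aryl aldehyde; the aryl bromide, the acetal and the phenol are inert.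

Step 11
Reactants: 16 3-bromo-5-(hydroxymethyl)-2-(methoxymethoxy)phenol
Product: 17 Ar*–Br ({[3-bromo-4-(methoxymethoxy)-5-(triisopropylsilyloxy)phenyl]methoxy}triisopropylsilane)
Conditions: i-Pr3SiCl (2.4 equiv), imidazole (5 equiv), DMF, rt → 40 °C
Reagents that add atoms: chlorotri(propan-2-yl)silane, CC(C)[Si](Cl)(C(C)C)C(C)C
Why: Silylation of the phenol and the benzylic alcohol; the triisopropylsilyl group is chosen because it migrates slowly between catechol oxygens and should survive organolithium, hydride and radical steps.

Step 12
Reactants: 13 methyl (1S,2S,4aS,8aR)-1-formyl-2,4a-dimethyl-5-methylidenedecahydronaphthalene-1-carboxylate; 17 Ar*–Br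
Product: 20 methyl (1S,2S,4aS,8aR)-1-{Ar*[(phenoxycarbonothioyl)oxy]methyl}-2,4a-dimethyl-5-methylidenedecahydronaphthalene-1-carboxylate (both C11 epimers), via aryllithium 18 (not isolated), via lithium alkoxide 19 (not isolated)
Conditions: 17 (1.3 equiv), t-BuLi (2.6 equiv), THF, −78 °C; 13, −78 → −50 °C; PhOC(S)Cl (1.6 equiv), −78 → −20 °C; used crude
Reagents that add atoms: O-phenyl carbonochloridothioate, S=C(Cl)Oc1ccccc1
Why: Bromine–lithium exchange gives 18, stabilised by the ortho acetal oxygen, and its 1,2-addition to the neopentyl aldehyde should be faster than attack on the shielded axial ester. Alkoxide 19 is thioacylated cold before retro-aldol cleavage can set in, and the C11 configuration is irrelevant because both epimers converge in step 13.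

Step 13
Reactants: 20 C11 O-phenyl thionocarbonate (both epimers)
Product: 21 methyl (1S,2S,4aS,8aR)-1-(Ar*-methyl)-2,4a-dimethyl-5-methylidenedecahydronaphthalene-1-carboxylate
Conditions: Bu3SnH (2 equiv), AIBN (0.2 equiv), toluene, 90 °C
Reagents that add atoms: none
Why: Barton–McCombie deoxygenation: the stannyl radical adds to C=S, β-scission gives the benzylic C11 radical and this takes hydrogen from Bu3SnH; the ester, the silyl ethers and the 1,1-disubstituted alkene are inert.

Step 14
Reactants: 21 methyl (1S,2S,4aS,8aR)-1-(Ar*-methyl)-2,4a-dimethyl-5-methylidenedecahydronaphthalene-1-carboxylate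
Product: 22 [(1S,2S,4aS,8aR)-1-(Ar*-methyl)-2,4a-dimethyl-5-methylidenedecahydronaphthalen-1-yl]methanol
Conditions: LiAlH4 (3 equiv), THF, 0 → 40 °C; aq. NaOH work-up
Reagents that add atoms: none
Why: Hydride reduction of a hindered axial ester to the neopentyl alcohol; LiAlH4 is small enough to reach a carbonyl syn-axial to 5-CH3, and the silyl ethers, the acetal and the alkene should tolerate it at this temperature.

Step 15
Reactants: 22 [(1S,2S,4aS,8aR)-1-(Ar*-methyl)-2,4a-dimethyl-5-methylidenedecahydronaphthalen-1-yl]methanol
Product: 24 O-{[(1S,2S,4aS,8aR)-1-(Ar*-methyl)-2,4a-dimethyl-5-methylidenedecahydronaphthalen-1-yl]methyl} S-methyl carbonodithioate, via sodium xanthate 23 (not isolated)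
Conditions: NaH, imidazole (cat.), THF, 0 °C; CS2, rt; MeI
Reagents that add atoms: carbon disulfide, S=C=S; iodomethane, CI
Why: Xanthate formation (alkoxide addition to CS2, then S-methylation); CS2 is small enough for the neopentyl alkoxide and nothing else in 22 is electrophilic or acidic.

Step 16
Reactants: 24 S-methyl xanthate of 22
Product: 25 {[3-(methoxymethoxy)-4-{[(1R,2S,4aS,8aS)-1,2,4a-trimethyl-5-methylidenedecahydronaphthalen-1-yl]methyl}... ]} written in short as Ar*–CH2–decalin: (1R,2S,4aS,8aS)-1-(Ar*-methyl)-1,2,4a-trimethyl-5-methylidenedecahydronaphthalene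
Conditions: Bu3SnH (5 equiv, 0.5 M), AIBN (portionwise), toluene, 110 °C
Reagents that add atoms: none
Why: Barton–McCombie deoxygenation of a primary xanthate, which needs the higher temperature for β-scission; the high Bu3SnH concentration should trap the neopentyl radical before hydrogen transfer from the syn-axial 5-CH3 can lead to rearrangement, and C9 is untouched (9β-CH3).

Step 17
Reactants: 25 (1R,2S,4aS,8aS)-1-(Ar*-methyl)-1,2,4a-trimethyl-5-methylidenedecahydronaphthalene
Product: 27 2-[(triisopropylsilyl)oxy]-4-{[(triisopropylsilyl)oxy]methyl}-6-{[(1R,2S,4aS,8aS)-1,2,4a-trimethyl-5-methylidenedecahydronaphthalen-1-yl]methyl}phenol, via aryl trimethylsilyl ether 26 (not isolated)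
Conditions: Me3SiOTf (2 equiv), 2,2'-bipyridyl (3 equiv), CH2Cl2, 0 °C → rt; then H2O
Reagents that add atoms: none
Why: Chemoselective cleavage of an aromatic methoxymethyl ether by Me3SiOTf/2,2'-bipyridyl: the aryl acetal is converted into silyl ether 26 under buffered, non-protic conditions that should spare the triisopropylsilyl ethers, the ionisable benzylic ether and the exocyclic alkene, and water then hydrolyses 26.

Step 18
Reactants: 27 free 2'-phenol
Product: 28 2-[(triisopropylsilyl)oxy]-4-{[(triisopropylsilyl)oxy]methyl}-6-{[(1R,2S,4aS,8aS)-1,2,4a-trimethyl-5-methylidenedecahydronaphthalen-1-yl]methyl}phenyl hydrogen sulfate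
Conditions: SO3·pyridine (5 equiv), pyridine, rt → 50 °C; handled as the pyridinium or sodium salt
Reagents that add atoms: sulfur trioxide–pyridine complex, [O-]S(=O)(=O)[n+]1ccccc1
Why: O-Sulfation of the single free phenol with SO3·pyridine; the regiochemistry is fixed by the protecting groups, and the non-anionic conditions disfavour silyl migration from O-3' to O-2'.

Step 19
Reactants: 28 bis-silylated aryl hydrogen sulfate
Product: 29 2-hydroxy-4-(hydroxymethyl)-6-{[(1R,2S,4aS,8aS)-1,2,4a-trimethyl-5-methylidenedecahydronaphthalen-1-yl]methyl}phenyl hydrogen sulfate (target)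
Conditions: Bu4NF (3 equiv), THF, 0 °C → rt; then sulfonic acid ion-exchange resin (H+ form), MeOH/H2O, 0 °C, freeze-drying
Reagents that add atoms: none
Why: Fluoride cleavage of both silyl ethers under basic conditions, in which an aryl sulfate monoester is stable; brief cold contact with the acidic resin should then give the hydrogen sulfate without moving the C4 alkene.

## Compound list

1 | hex-5-enal | C=CCCCC=O | starting material
2 | isopropenylmagnesium bromide | CC(=C)[Mg]Br | starting material
3 | (±)-2-methylocta-1,7-dien-3-ol | C=C(C)C(O)CCCC=C | intermediate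
4 | triethyl orthoacetate | CCOC(C)(OCC)OCC | starting material
5 | 3-[(1-ethoxyethenyl)oxy]-2-methylocta-1,7-diene (mixed ketene acetal, not isolated) | C=C(OCC)OC(CCCC=C)C(C)=C | intermediate
6 | ethyl (4E)-4-methyldeca-4,9-dienoate | CCOC(=O)CC/C(C)=C/CCCC=C | intermediate
7 | (4E)-4-methyldeca-4,9-dienal | O=CCC/C(C)=C/CCCC=C | intermediate
8 | dimethyl malonate | COC(=O)CC(=O)OC | starting material
9 | dimethyl 2-[(4E)-4-methyldeca-4,9-dien-1-ylidene]propanedioate | COC(=O)C(C(=O)OC)=CCC/C(C)=C/CCCC=C | intermediate
10 | dimethyl 2-[(2S,5E)-5-methylundeca-5,10-dien-2-yl]propanedioate | COC(=O)C(C(=O)OC)[C@@H](C)CC/C(C)=C/CCCC=C | intermediate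
11 | dimethyl (2S,4aS,8aR)-2,4a-dimethyl-5-methylideneoctahydronaphthalene-1,1(2H)-dicarboxylate (trans-decalin; 5β-CH3, 8β-CH3, 10α-H) | C=C1CCC[C@H]2C(C(=O)OC)(C(=O)OC)[C@@H](C)CC[C@]12C | intermediate
12 | methyl (1S,2S,4aS,8aR)-1-(hydroxymethyl)-2,4a-dimethyl-5-methylidenedecahydronaphthalene-1-carboxylate (9α-CH2OH, 9β-CO2Me) | C=C1CCC[C@H]2[C@](C(=O)OC)(CO)[C@@H](C)CC[C@]12C | intermediate
13 | methyl (1S,2S,4aS,8aR)-1-formyl-2,4a-dimethyl-5-methylidenedecahydronaphthalene-1-carboxylate | C=C1CCC[C@H]2[C@](C(=O)OC)(C=O)[C@@H](C)CC[C@]12C | intermediate
14 | 3-bromo-4,5-dihydroxybenzaldehyde | O=Cc1cc(Br)c(O)c(O)c1 | starting material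
15 | 3-bromo-5-hydroxy-4-(methoxymethoxy)benzaldehyde | O=Cc1cc(Br)c(OCOC)c(O)c1 | intermediate
16 | 3-bromo-5-(hydroxymethyl)-2-(methoxymethoxy)phenol | OCc1cc(Br)c(OCOC)c(O)c1 | intermediate
17 | {[3-bromo-4-(methoxymethoxy)-5-(triisopropylsilyloxy)phenyl]methoxy}triisopropylsilane (Ar*–Br) | CC(C)[Si](OCc1cc(Br)c(OCOC)c(O[Si](C(C)C)(C(C)C)C(C)C)c1)(C(C)C)C(C)C | intermediate
18 | Ar*–Li, aryllithium from 17 (not isolated) | [Li]c1cc(CO[Si](C(C)C)(C(C)C)C(C)C)cc(O[Si](C(C)C)(C(C)C)C(C)C)c1OCOC | intermediate
19 | lithium alkoxide of the 13 + 18 adduct, C11 epimers (not isolated) | C=C1CCC[C@H]2[C@](C(=O)OC)(C([O-])c3cc(CO[Si](C(C)C)(C(C)C)C(C)C)cc(O[Si](C(C)C)(C(C)C)C(C)C)c3OCOC)[C@@H](C)CC[C@]12C.[Li+] | intermediate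
20 | methyl (1S,2S,4aS,8aR)-1-{Ar*[(phenoxycarbonothioyl)oxy]methyl}-2,4a-dimethyl-5-methylidenedecahydronaphthalene-1-carboxylate, C11 epimers | C=C1CCC[C@H]2[C@](C(=O)OC)(C(OC(=S)Oc3ccccc3)c3cc(CO[Si](C(C)C)(C(C)C)C(C)C)cc(O[Si](C(C)C)(C(C)C)C(C)C)c3OCOC)[C@@H](C)CC[C@]12C | intermediate
21 | methyl (1S,2S,4aS,8aR)-1-(Ar*-methyl)-2,4a-dimethyl-5-methylidenedecahydronaphthalene-1-carboxylate (9α-CH2Ar*, 9β-CO2Me) | C=C1CCC[C@H]2[C@](C(=O)OC)(Cc3cc(CO[Si](C(C)C)(C(C)C)C(C)C)cc(O[Si](C(C)C)(C(C)C)C(C)C)c3OCOC)[C@@H](C)CC[C@]12C | intermediate
22 | [(1S,2S,4aS,8aR)-1-(Ar*-methyl)-2,4a-dimethyl-5-methylidenedecahydronaphthalen-1-yl]methanol (9β-CH2OH) | C=C1CCC[C@H]2[C@](CO)(Cc3cc(CO[Si](C(C)C)(C(C)C)C(C)C)cc(O[Si](C(C)C)(C(C)C)C(C)C)c3OCOC)[C@@H](C)CC[C@]12C | intermediate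
23 | sodium O-alkyl xanthate of 22 (not isolated) | C=C1CCC[C@H]2[C@](COC(=S)[S-])(Cc3cc(CO[Si](C(C)C)(C(C)C)C(C)C)cc(O[Si](C(C)C)(C(C)C)C(C)C)c3OCOC)[C@@H](C)CC[C@]12C.[Na+] | intermediate
24 | O-alkyl S-methyl xanthate of 22 | C=C1CCC[C@H]2[C@](COC(=S)SC)(Cc3cc(CO[Si](C(C)C)(C(C)C)C(C)C)cc(O[Si](C(C)C)(C(C)C)C(C)C)c3OCOC)[C@@H](C)CC[C@]12C | intermediate
25 | (1R,2S,4aS,8aS)-1-(Ar*-methyl)-1,2,4a-trimethyl-5-methylidenedecahydronaphthalene (9β-CH3, 9α-CH2Ar*) | C=C1CCC[C@H]2[C@](C)(Cc3cc(CO[Si](C(C)C)(C(C)C)C(C)C)cc(O[Si](C(C)C)(C(C)C)C(C)C)c3OCOC)[C@@H](C)CC[C@]12C | intermediate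
26 | 2'-O-trimethylsilyl ether of 27 (not isolated) | C=C1CCC[C@H]2[C@](C)(Cc3cc(CO[Si](C(C)C)(C(C)C)C(C)C)cc(O[Si](C(C)C)(C(C)C)C(C)C)c3O[Si](C)(C)C)[C@@H](C)CC[C@]12C | intermediate
27 | 2-[(triisopropylsilyl)oxy]-4-{[(triisopropylsilyl)oxy]methyl}-6-{[(1R,2S,4aS,8aS)-1,2,4a-trimethyl-5-methylidenedecahydronaphthalen-1-yl]methyl}phenol | C=C1CCC[C@H]2[C@](C)(Cc3cc(CO[Si](C(C)C)(C(C)C)C(C)C)cc(O[Si](C(C)C)(C(C)C)C(C)C)c3O)[C@@H](C)CC[C@]12C | intermediate
28 | 2-[(triisopropylsilyl)oxy]-4-{[(triisopropylsilyl)oxy]methyl}-6-{[(1R,2S,4aS,8aS)-1,2,4a-trimethyl-5-methylidenedecahydronaphthalen-1-yl]methyl}phenyl hydrogen sulfate | C=C1CCC[C@H]2[C@](C)(Cc3cc(CO[Si](C(C)C)(C(C)C)C(C)C)cc(O[Si](C(C)C)(C(C)C)C(C)C)c3OS(=O)(=O)O)[C@@H](C)CC[C@]12C | intermediate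
29 | 2-hydroxy-4-(hydroxymethyl)-6-{[(1R,2S,4aS,8aS)-1,2,4a-trimethyl-5-methylidenedecahydronaphthalen-1-yl]methyl}phenyl hydrogen sulfate | C=C1CCC[C@H]2[C@](C)(Cc3cc(CO)cc(O)c3OS(=O)(=O)O)[C@@H](C)CC[C@]12C | target

## Step count and least certain steps

Total: 19 steps (16 in the terpenoid line, 3 for the arene 17). Longest linear sequence: 16 steps (steps 1–8 and 12–19).

**Step 6 (key step).** The most likely failure is oxidation of the tertiary C5 radical by divalent copper or trivalent manganese, or 1,5-hydrogen transfer from C3, before the slow 6-exo closure. Either process ends the cascade after one ring. Incomplete trans selectivity at the ring fusion is the second risk, because C5 is set in a stepwise radical event. The fallback replaces the oxidative cascade by a phenylselenyl group transfer, in which no metal oxidant is present. Starting from 10, deprotonation (NaH, THF, 0 °C) and PhSeCl give the phenylselanyl malonate F1. Irradiation of F1 in dilute benzene starts a chain in which the malonyl radical cyclises twice and the final primary radical takes PhSe from F1, giving the primary selenide F2. Oxidation of F2 (H2O2, pyridine, CH2Cl2, 0 °C → rt) and syn-elimination of the selenoxide, which has its only β-hydrogen on C4, return to 11.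

**Step 7.** The risk is loss of group selectivity between the two esters, or over-reduction, because both esters are neopentyl. The fallback separates them by hydrolysis and not by hydride. From 11, saponification of the exposed equatorial ester (KOH, aq. MeOH, 60 °C) gives the acid ester F3. Oxalyl chloride with catalytic DMF converts F3 into the acid chloride F4, and LiAlH(Ot-Bu)3 (THF, −78 °C) reduces F4 to the aldehyde, rejoining the route at 13.

**Step 9.** The risk is poor regioselectivity in the mono-protection (attack at O-5 or double alkylation). The fallback reverses the order of protection through the dianion. From 14, NaH (2.1 equiv, THF/DMF, 0 °C) forms the dianion, in which the less stabilised 5-phenoxide is the more nucleophilic, and i-Pr3SiCl (1.0 equiv) gives the 5-O-silyl ether F5. MOMCl/i-Pr2NEt then caps the remaining 4-OH to give F6. NaBH4 reduces F6 to the benzylic alcohol F7, and i-Pr3SiCl/imidazole converts F7 into 17.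

**Step 16.** The risk is slow β-scission of the primary xanthate adduct radical, which returns alcohol 22 after work-up, together with translocation of the neopentyl radical to the syn-axial methyl group and homoallyl rearrangement. The fallback removes the oxygen through a hydrazone. From 22, Dess–Martin oxidation gives the axial aldehyde F8, and TsNHNH2 (EtOH, 50 °C) gives the tosylhydrazone F9. Reduction of F9 with catecholborane (CHCl3, 0 °C) followed by NaOAc·3H2O at reflux releases N2 and gives 25.

**Step 18.** The risk is sluggish sulfation of a phenol flanked by two ortho substituents, and base-induced silyl migration from O-3' to O-2', which would misplace the sulfate. The fallback installs a protected sulfate as a neutral diester. From 27, 2,2,2-trichloroethyl chlorosulfate with Et3N and DMAP (THF, 0 °C → rt) gives the aryl trichloroethyl sulfate F10, which can be purified on silica. Zinc dust with HCO2NH4 in MeOH then removes the trichloroethyl group and gives 28.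

## Further compounds

F1 | step 6 | dimethyl 2-[(2S,5E)-5-methylundeca-5,10-dien-2-yl]-2-(phenylselanyl)propanedioate | COC(=O)C([Se]c1ccccc1)(C(=O)OC)[C@@H](C)CC/C(C)=C/CCCC=C
F2 | step 6 | dimethyl 2,4a-dimethyl-5-[(phenylselanyl)methyl]octahydronaphthalene-1,1(2H)-dicarboxylate (ring configuration of 11; C4 epimers) | c1ccccc1[Se]CC1CCC[C@H]2C(C(=O)OC)(C(=O)OC)[C@@H](C)CC[C@]12C
F3 | step 7 | 9α-carboxylic acid 9β-methyl ester (1-(methoxycarbonyl)-2,4a-dimethyl-5-methylidenedecahydronaphthalene-1-carboxylic acid, ring configuration of 11) | C=C1CCC[C@H]2[C@](C(=O)OC)(C(=O)O)[C@@H](C)CC[C@]12C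
F4 | step 7 | methyl 1-(chlorocarbonyl)-2,4a-dimethyl-5-methylidenedecahydronaphthalene-1-carboxylate (9α-COCl, 9β-CO2Me) | C=C1CCC[C@H]2[C@](C(=O)OC)(C(=O)Cl)[C@@H](C)CC[C@]12C
F5 | step 9 | 3-bromo-4-hydroxy-5-[(triisopropylsilyl)oxy]benzaldehyde | O=Cc1cc(Br)c(O)c(O[Si](C(C)C)(C(C)C)C(C)C)c1
F6 | step 9 | 3-bromo-4-(methoxymethoxy)-5-[(triisopropylsilyl)oxy]benzaldehyde | O=Cc1cc(Br)c(OCOC)c(O[Si](C(C)C)(C(C)C)C(C)C)c1
F7 | step 9 | {3-bromo-4-(methoxymethoxy)-5-[(triisopropylsilyl)oxy]phenyl}methanol | OCc1cc(Br)c(OCOC)c(O[Si](C(C)C)(C(C)C)C(C)C)c1
F8 | step 16 | 1-(Ar*-methyl)-2,4a-dimethyl-5-methylidenedecahydronaphthalene-1-carbaldehyde (9β-CHO, ring configuration of 22) | C=C1CCC[C@H]2[C@](C=O)(Cc3cc(CO[Si](C(C)C)(C(C)C)C(C)C)cc(O[Si](C(C)C)(C(C)C)C(C)C)c3OCOC)[C@@H](C)CC[C@]12C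
F9 | step 16 | 4-methylbenzenesulfonohydrazone of F8 | C=C1CCC[C@H]2[C@](C=NNS(=O)(=O)c3ccc(C)cc3)(Cc3cc(CO[Si](C(C)C)(C(C)C)C(C)C)cc(O[Si](C(C)C)(C(C)C)C(C)C)c3OCOC)[C@@H](C)CC[C@]12C
F10 | step 18 | aryl 2,2,2-trichloroethyl sulfate of 27 | C=C1CCC[C@H]2[C@](C)(Cc3cc(CO[Si](C(C)C)(C(C)C)C(C)C)cc(O[Si](C(C)C)(C(C)C)C(C)C)c3OS(=O)(=O)OCC(Cl)(Cl)Cl)[C@@H](C)CC[C@]12C
A1 | alternative 1 | 6-ethenyl-1,4-dioxaspiro[4.5]dec-6-ene | C=CC1=CCCCC12OCCO2
A2 | alternative 1 | tiglic aldehyde, (2E)-2-methylbut-2-enal | C/C=C(\C)C=O
A3 | alternative 1 | 9-formyl-8β,9β-dimethyl-5(6)-octalin 4-ethylene ketal (10α-H) | O1CCOC12CCC[C@H]3[C@](C)(C=O)[C@@H](C)CC=C23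
A4 | alternative 2 | (2E)-6-[2-(2,7-dihydrothiepin-3-yl)-1,3-dioxolan-2-yl]-2-methylhex-2-enal | O=C/C(C)=C/CCCC1(OCCO1)C1=CC=CCSC1
A5 | alternative 2 | sulfide-bridged 6-octalin 9-carbaldehyde 4-ethylene ketal | O1CCOC12CCC[C@H]3[C@](C)(C=O)[C@@H](CSC4)C=C[C@]234
A6 | alternative 3 | sclareolide | CC1(C)CCC[C@@]2(C)[C@H]1CC[C@@]1(C)OC(=O)C[C@H]21
A7 | alternative 3 | methyl 3,4-dimethoxy-5-[(drim-8(12)-en-11-yl)]benzoate (5α-H, 9α-H, 10β-CH3) | C=C1CC[C@H]2C(C)(C)CCC[C@]2(C)[C@H]1Cc1cc(C(=O)OC)cc(OC)c1OC
A8 | alternative 3 | methyl 3,4-dimethoxy-5-{[(1R,2S,4aS,8aS)-1,2,4a-trimethyl-5-methylidenedecahydronaphthalen-1-yl]methyl}benzoate | C=C1CCC[C@H]2[C@](C)(Cc3cc(C(=O)OC)cc(OC)c3OC)[C@@H](C)CC[C@]12C
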